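Ring A of the target (O, C10, C1, C2, C3, C4, C5 in germacrane numbering) is cis-2,6-dimethylcyclohexanone plus one oxygen atom. The precursor of the key step is therefore (2R,6S)-2,6-dimethyl-2-propargylcyclohexanone, made in one step by enantioselective deprotonation and alkylation of the meso ketone. Baeyer–Villiger oxidation inserts oxygen between the C5 carbonyl and the quaternary C10 with retention: in one operation the six-membered carbocycle becomes the seven-membered oxacycle and the all-carbon quaternary centre becomes the tertiary ether centre. After removal of the C5 carbonyl, hydrogen abstraction from the only O–CH2 group closes ring B (C5–C6) onto a vinyl ketone; C7, C9 and C8 are then set from the exo face.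

Key step: step 2

Remark on numbering: ring A = O, C10, C1, C2, C3, C4, C5 (methyls on C4 and C10); ring B = O, C5, C6, C7, C8, C9, C10; the lactone (C11, C12, C13) sits on C7/C8 and the ester on C9. In the bicyclic names, bicycle C1 = germacrane C10, C3 = C8, C6 = C5, C7 = C4.

Assumption: the (S,S)-amide is taken to give the (S)-enolate 2, by analogy with the sense of this base class on 4-substituted cyclohexanones; if the sense proves opposite, the (R,R)-amide is used with no other change. The meso cis ketone 1 is used free of its trans isomer.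

Step 1
Reactants: 1 cis-2,6-dimethylcyclohexan-1-one
Product: 3 (2R,6S)-2,6-dimethyl-2-(prop-2-yn-1-yl)cyclohexan-1-one, via lithium enolate 2 (not isolated)
Conditions: (S,S)-bis(1-phenylethyl)amine, n-BuLi, LiCl, THF, 0 → −78 °C; 1, −78 °C; then propargyl bromide, HMPA, −78 → −20 °C
Reagents that add atoms: propargyl bromide, C#CCBr
Why: Enantioselective deprotonation (chiral lithium amide desymmetrisation, with LiCl to keep the selectivity high when the electrophile is added afterwards) removes one of the two enantiotopic axial α-protons of the meso ketone, so the untouched α-carbon becomes the C4 stereocenter, and the tetrasubstituted enolate 2 is then alkylated (ketone enolate SN2 alkylation) by attack anti to the pseudo-axial C4 methyl, which sets the quaternary C10 with propargyl trans to that methyl.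

Step 2
Reactants: 3 (2R,6S)-2,6-dimethyl-2-(prop-2-yn-1-yl)cyclohexan-1-one
Product: 5 (3S,7R)-3,7-dimethyl-7-(prop-2-yn-1-yl)oxepan-2-one, via Criegee adduct 4 (not isolated)
Conditions: m-CPBA, Na2HPO4, CH2Cl2, 0 °C → rt
Reagents that add atoms: m-chloroperoxybenzoic acid, OOC(=O)c1cccc(Cl)c1
Why: Baeyer–Villiger oxidation: the peracid adds to the C5 carbonyl to give Criegee adduct 4, and the C5–C10 bond antiperiplanar to the O–O bond migrates to oxygen as 3-chlorobenzoate leaves. No ring is closed by cyclisation; the six-membered carbocycle (C5, C10, C1, C2, C3, C4) is enlarged by oxygen insertion to the seven-membered lactone that is ring A of the target. No new stereocenter is formed: C10 migrates with retention, so the quaternary carbon set in step 1 becomes the tertiary ether centre, and C4 is not epimerised under the buffered conditions. The step needs migration of the quaternary C10 rather than the secondary C4, which the higher migratory aptitude of the tertiary alkyl group secures. It also needs chemoselectivity over the alkyne, which peracids attack only slowly.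

Step 3
Reactants: 5 (3S,7R)-3,7-dimethyl-7-(prop-2-yn-1-yl)oxepan-2-one
Product: 7 (2R,6S)-2,6-dimethyl-2-(prop-2-yn-1-yl)oxepane, via aluminium lactolate 6 (not isolated)
Conditions: i-Bu2AlH, CH2Cl2, −78 °C; then Et3SiH, BF3·OEt2, −78 → −20 °C
Reagents that add atoms: none
Why: Hydride addition at −78 °C stops at the tetrahedral aluminium lactolate, which BF3 ionises to the cyclic oxocarbenium ion that Et3SiH reduces (lactone-to-ether reductive deoxygenation by ionic hydrogenation), so ring A stays closed and no stereocenter is touched.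

Step 4
Reactants: 7 (2R,6S)-2,6-dimethyl-2-(prop-2-yn-1-yl)oxepane
Product: 8 1-[(2R,6S)-2,6-dimethyloxepan-2-yl]propan-2-one
Conditions: Ph3PAuCl (2 mol%), AgOSO2CF3 (2 mol%), MeOH/H2O, 60 °C
Reagents that add atoms: water, O
Why: Cationic gold activates the terminal alkyne towards Markovnikov addition of water (alkyne hydration), giving the methyl ketone without creating a stereocenter.

Step 5
Reactants: 8 1-[(2R,6S)-2,6-dimethyloxepan-2-yl]propan-2-one
Product: 12 1-[(2R,6S)-2,6-dimethyloxepan-2-yl]but-3-en-2-one, via lithium enolate 9 (not isolated), via Mannich base 10 (not isolated), via methiodide 11 (not isolated)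
Conditions: LiN(i-Pr)2, THF, −78 °C; CH2=NMe2+ I−, −78 → 0 °C; MeI, CH2Cl2, rt; then aq. NaHCO3
Reagents that add atoms: dimethyl(methylene)ammonium iodide (Eschenmoser's salt), C=[N+](C)C.[I-]
Why: Kinetic deprotonation at the methyl group (the other α-carbon is neopentyl) and Mannich reaction with the iminium salt give base 10, whose quaternisation and E1cB elimination deliver the vinyl ketone (Mannich-elimination α-methylenation), no stereocenter being formed.

Step 6
Reactants: 12 1-[(2R,6S)-2,6-dimethyloxepan-2-yl]but-3-en-2-one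
Product: 13 (1R,6R,7S)-1,7-dimethyl-11-oxabicyclo[4.4.1]undecan-3-one
Conditions: (n-Bu4N)4[W10O32] (2 mol%), MeCN (0.005 M), 390 nm LED, N2, rt
Reagents that add atoms: none
Why: Photoexcited decatungstate abstracts hydrogen from C5, the only O–CH2 group (C10 is quaternary), and the nucleophilic α-alkoxy radical adds to the enone terminus C6 in a polarity-matched 7-endo Giese cyclisation that closes ring B before hydrogen is returned to the α-keto radical, the tether from C10 forcing the new C5–C6 bond cis to it and thereby setting C5.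

Step 7
Reactants: 13 (1R,6R,7S)-1,7-dimethyl-11-oxabicyclo[4.4.1]undecan-3-one
Product: 15 methyl [(1R,4R,6R,7S)-1,7-dimethyl-3-oxo-11-oxabicyclo[4.4.1]undecan-4-yl]acetate, via lithium enolate 14 (not isolated)
Conditions: LiN(i-Pr)2, THF, −78 °C; then BrCH2CO2Me, DMPU, −78 → −40 °C
Reagents that add atoms: methyl bromoacetate, COC(=O)CBr
Why: Kinetic deprotonation takes place at C7 because C9 is neopentyl, and SN2 alkylation of enolate 14 (ketone enolate alkylation) occurs on the exo face, opposite the C1–C4 carbon bridge of ring A (germacrane numbering), which sets C7.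

Step 8
Reactants: 15 methyl [(1R,4R,6R,7S)-1,7-dimethyl-3-oxo-11-oxabicyclo[4.4.1]undecan-4-yl]acetate
Product: 17 methyl [(1R,2R,4R,6R,7S)-2-hydroxy-1,7-dimethyl-3-oxo-11-oxabicyclo[4.4.1]undecan-4-yl]acetate, via potassium enolate 16 (not isolated)
Conditions: KN(SiMe3)2, THF, −78 °C; then 2-(phenylsulfonyl)-3-phenyloxaziridine, −78 °C; AcOH quench
Reagents that add atoms: 2-(phenylsulfonyl)-3-phenyloxaziridine, O=S(=O)(N1OC1c1ccccc1)c1ccccc1
Why: The silylamide removes a proton from the C9 methylene of the ketone in preference to the C7 methine and the less acidic ester, and the oxaziridine transfers oxygen to the exo face of enolate 16 (Davis oxidation), which sets C9.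

Step 9
Reactants: 17 methyl [(1R,2R,4R,6R,7S)-2-hydroxy-1,7-dimethyl-3-oxo-11-oxabicyclo[4.4.1]undecan-4-yl]acetate
Product: 19 (4S,5R,7R,8R,9S,10R)-5,10-epoxy-9-hydroxy-13-norgermacran-12,8-olide, via diol ester 18 (not isolated)
Conditions: Me4NBH(OAc)3, MeCN/AcOH, −30 → 0 °C; then camphorsulfonic acid (cat.), CH2Cl2, rt
Reagents that add atoms: none
Why: The C9 hydroxyl binds boron and delivers hydride to the same face of the C8 carbonyl (hydroxyl-directed triacetoxyborohydride reduction, Saksena–Evans type), which sets C8 with its oxygen trans to both neighbours, and acid-catalysed lactonisation of diol 18 then closes the trans-fused γ-lactone with loss of methanol.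

Step 10
Reactants: 19 (4S,5R,7R,8R,9S,10R)-5,10-epoxy-9-hydroxy-13-norgermacran-12,8-olide
Product: 23 (4S,5R,7R,8R,9S,10R)-5,10-epoxy-9-hydroxygermacr-11(13)-en-12,8-olide, via dilithium alkoxide-enolate 20 (not isolated), via Mannich base 21 (not isolated), via methiodide 22 (not isolated)
Conditions: LiN(i-Pr)2 (2.2 equiv), THF, −78 °C; CH2=NMe2+ I−, −78 → 0 °C; aqueous work-up; MeI, CH2Cl2, rt; then aq. NaHCO3
Reagents that add atoms: dimethyl(methylene)ammonium iodide (Eschenmoser's salt), C=[N+](C)C.[I-]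
Why: Double deprotonation gives alkoxide-enolate 20, whose Mannich reaction with the iminium salt followed by N-methylation and elimination installs the exocyclic methylene (Mannich-elimination α-methylenation of a lactone) without forming a stereocenter in the product.

Step 11
Reactants: 23 (4S,5R,7R,8R,9S,10R)-5,10-epoxy-9-hydroxygermacr-11(13)-en-12,8-olide; 24 (R)-2-methylbutanoic acid
Product: 26 (4S,5R,7R,8R,9S,10R)-5,10-epoxy-9-[(2R)-2-methylbutanoyloxy]germacr-11(13)-en-12,8-olide (CNP0136059.1), via O-acylisourea 25 (not isolated)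
Conditions: DCC, DMAP (cat.), CH2Cl2, 0 °C → rt
Reagents that add atoms: none
Why: Carbodiimide activation of the acid with DMAP catalysis (Steglich esterification) acylates the C9 hydroxyl with retention at C9, and the non-enolising conditions preserve the α-stereocenter of the acyl group.

Compound list
1 | cis-2,6-dimethylcyclohexan-1-one (meso, commercial) | C[C@H]1CCC[C@@H](C)C1=O | starting material
2 | lithium (S)-2,6-dimethylcyclohex-1-en-1-olate (formed in situ) | [Li]OC1=C(C)CCC[C@@H]1C | intermediate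
3 | (2R,6S)-2,6-dimethyl-2-(prop-2-yn-1-yl)cyclohexan-1-one | O=C1[C@@](C)(CC#C)CCC[C@@H]1C | intermediate
4 | Criegee adduct of 3: 1-hydroxy-2,6-dimethyl-2-(prop-2-yn-1-yl)cyclohexyl 3-chloroperoxybenzoate (formed in situ) | OC1(OOC(=O)c2cccc(Cl)c2)[C@@](C)(CC#C)CCC[C@@H]1C | intermediate
5 | (3S,7R)-3,7-dimethyl-7-(prop-2-yn-1-yl)oxepan-2-one | O=C1O[C@@](C)(CC#C)CCC[C@@H]1C | intermediate
6 | diisobutylaluminium lactolate of 5 (formed in situ) | CC(C)C[Al](CC(C)C)OC1O[C@@](C)(CC#C)CCC[C@@H]1C | intermediate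
7 | (2R,6S)-2,6-dimethyl-2-(prop-2-yn-1-yl)oxepane | C1O[C@@](C)(CC#C)CCC[C@@H]1C | intermediate
8 | 1-[(2R,6S)-2,6-dimethyloxepan-2-yl]propan-2-one | C1O[C@@](C)(CC(C)=O)CCC[C@@H]1C | intermediate
9 | lithium 3-[(2R,6S)-2,6-dimethyloxepan-2-yl]prop-1-en-2-olate (formed in situ) | C1O[C@@](C)(CC(=C)O[Li])CCC[C@@H]1C | intermediate
10 | 4-(dimethylamino)-1-[(2R,6S)-2,6-dimethyloxepan-2-yl]butan-2-one (formed in situ) | C1O[C@@](C)(CC(=O)CCN(C)C)CCC[C@@H]1C | intermediate
11 | 4-[(2R,6S)-2,6-dimethyloxepan-2-yl]-N,N,N-trimethyl-3-oxobutan-1-aminium iodide (formed in situ) | C1O[C@@](C)(CC(=O)CC[N+](C)(C)C)CCC[C@@H]1C.[I-] | intermediate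
12 | 1-[(2R,6S)-2,6-dimethyloxepan-2-yl]but-3-en-2-one | C1O[C@@](C)(CC(=O)C=C)CCC[C@@H]1C | intermediate
13 | (1R,6R,7S)-1,7-dimethyl-11-oxabicyclo[4.4.1]undecan-3-one | O=C2CC[C@H]1O[C@](C)(CCC[C@@H]1C)C2 | intermediate
14 | lithium (1R,6R,7S)-1,7-dimethyl-11-oxabicyclo[4.4.1]undec-3-en-3-olate (formed in situ) | [Li]OC2=CC[C@H]1O[C@](C)(CCC[C@@H]1C)C2 | intermediate
15 | methyl [(1R,4R,6R,7S)-1,7-dimethyl-3-oxo-11-oxabicyclo[4.4.1]undecan-4-yl]acetate | O=C2[C@@H](CC(=O)OC)C[C@H]1O[C@](C)(CCC[C@@H]1C)C2 | intermediate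
16 | potassium (1R,4R,6R,7S)-4-(2-methoxy-2-oxoethyl)-1,7-dimethyl-11-oxabicyclo[4.4.1]undec-2-en-3-olate (formed in situ) | [K]OC=2[C@@H](CC(=O)OC)C[C@H]1O[C@](C)(CCC[C@@H]1C)C=2 | intermediate
17 | methyl [(1R,2R,4R,6R,7S)-2-hydroxy-1,7-dimethyl-3-oxo-11-oxabicyclo[4.4.1]undecan-4-yl]acetate | O=C2[C@@H](CC(=O)OC)C[C@H]1O[C@](C)(CCC[C@@H]1C)[C@H]2O | intermediate
18 | methyl [(1R,2S,3R,4R,6R,7S)-2,3-dihydroxy-1,7-dimethyl-11-oxabicyclo[4.4.1]undecan-4-yl]acetate (formed in situ) | O[C@@H]2[C@@H](CC(=O)OC)C[C@H]1O[C@](C)(CCC[C@@H]1C)[C@H]2O | intermediate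
19 | (4S,5R,7R,8R,9S,10R)-5,10-epoxy-9-hydroxy-13-norgermacran-12,8-olide | C1C(=O)O[C@@H]2[C@@H]1C[C@H]1O[C@](C)(CCC[C@@H]1C)[C@H]2O | intermediate
20 | dilithium alkoxide-enolate of 19 (formed in situ) | C1=C(O[Li])O[C@@H]2[C@@H]1C[C@H]1O[C@](C)(CCC[C@@H]1C)[C@H]2O[Li] | intermediate
21 | 13-(dimethylamino)-5,10-epoxy-9-hydroxygermacran-12,8-olide, C11 epimers (formed in situ) | CN(C)CC1C(=O)O[C@@H]2[C@@H]1C[C@H]1O[C@](C)(CCC[C@@H]1C)[C@H]2O | intermediate
22 | N-methyl iodide of 21 (formed in situ) | C[N+](C)(C)CC1C(=O)O[C@@H]2[C@@H]1C[C@H]1O[C@](C)(CCC[C@@H]1C)[C@H]2O.[I-] | intermediate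
23 | (4S,5R,7R,8R,9S,10R)-5,10-epoxy-9-hydroxygermacr-11(13)-en-12,8-olide | C=C1C(=O)O[C@@H]2[C@@H]1C[C@H]1O[C@](C)(CCC[C@@H]1C)[C@H]2O | intermediate
24 | (R)-2-methylbutanoic acid (commercial) | CC[C@@H](C)C(=O)O | starting material
25 | O-acylisourea from 24 and DCC (formed in situ) | CC[C@@H](C)C(=O)OC(=NC1CCCCC1)NC1CCCCC1 | intermediate
26 | (4S,5R,7R,8R,9S,10R)-5,10-epoxy-9-[(2R)-2-methylbutanoyloxy]germacr-11(13)-en-12,8-olide (CNP0136059.1) | C=C1C(=O)O[C@@H]2[C@@H]1C[C@H]1O[C@](C)(CCC[C@@H]1C)[C@H]2OC(=O)[C@H](C)CC | target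

Total step count: 11. Longest linear sequence: 11 steps (1 → 26); acid 24 is used as purchased.

Steps most likely to fail

Step 6. The intramolecular radical addition may be outrun by intermolecular addition to a second enone, or the vinyl ketone may degrade under irradiation. The fallback closes ring B by polar C-glycosylation and ring-closing metathesis. It sets out from lactone 5. Reductive acetylation (i-Bu2AlH, then Ac2O, pyridine, DMAP, −78 °C) should give the acetoxy acetal (3S,7R)-3,7-dimethyl-7-(prop-2-yn-1-yl)oxepan-2-yl acetate F1. Allyltrimethylsilane with BF3·OEt2 should give (2R,6S,7R)-2,6-dimethyl-7-(prop-2-en-1-yl)-2-(prop-2-yn-1-yl)oxepane F2; attack anti to the C4 methyl is expected but not secured, and only this 2,7-cis isomer can cyclise later. Hydration (Ph3PAuCl, AgOSO2CF3, MeOH/H2O) should give 1-[(2R,6S,7R)-2,6-dimethyl-7-(prop-2-en-1-yl)oxepan-2-yl]propan-2-one F3. Kinetic silylation (LiN(i-Pr)2, Me3SiCl, −78 °C) should give its 2-(trimethylsilyloxy)allyl enol ether F4. Ring-closing metathesis with the second-generation Grubbs catalyst should close ring B as [(1R,6R,7S)-1,7-dimethyl-11-oxabicyclo[4.4.1]undec-3-en-3-yl]oxy(trimethyl)silane F5. Hydrolysis of the silyl enol ether with dilute aqueous HCl in THF then returns to the route at ketone 13.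

Step 8. Enolisation of 15 may lose regioselectivity (C7 methine or ester α-CH2 instead of C9), or the C9 enolate may open the ether bridge by β-elimination. The fallback makes C9 the only enolisable position. It sets out from 13. Dehydrogenation with IBX (2-iodoxybenzoic acid, DMSO, 70 °C) can only introduce the C6=C7 double bond and should give (1R,6S,7S)-1,7-dimethyl-11-oxabicyclo[4.4.1]undec-4-en-3-one F6. LiN(i-Pr)2 followed by the oxaziridine should give its exo 2-hydroxy derivative F7. Silylation (t-BuMe2SiOSO2CF3, 2,6-lutidine) should give the tert-butyldimethylsilyl ether F8. Conjugate reduction with K[sec-Bu3BH] and trapping of the regiospecific C7 enolate with methyl bromoacetate should give the 2-silyloxy keto ester F9. HF·pyridine removes the silyl group and returns to the route at 17.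

Step 9. Hydride delivery at C8 may show poor facial selectivity, so that the C8 epimer (and from it the cis-fused lactone) predominates. The fallback introduces the lactone oxygen with inversion. It sets out from 17. Reduction with Li[sec-Bu3BH] (THF, −78 °C), which should attack anti to the two exo neighbours, is expected to give the C3-epimeric diol ester methyl [(1R,2S,3S,4R,6R,7S)-2,3-dihydroxy-1,7-dimethyl-11-oxabicyclo[4.4.1]undecan-4-yl]acetate F10. Saponification (LiOH, THF/H2O) should give the corresponding hydroxy acid F11. Mitsunobu lactonisation (PPh3, DIAD, toluene, 0 °C) displaces the activated C8 hydroxyl by the carboxylate with inversion and returns to the route at 19.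

Further compounds
F1 | step 6 | (3S,7R)-3,7-dimethyl-7-(prop-2-yn-1-yl)oxepan-2-yl acetate (both anomers) | CC(=O)OC1O[C@@](C)(CC#C)CCC[C@@H]1C
F2 | step 6 | (2R,6S,7R)-2,6-dimethyl-7-(prop-2-en-1-yl)-2-(prop-2-yn-1-yl)oxepane | C=CC[C@H]1O[C@@](C)(CC#C)CCC[C@@H]1C
F3 | step 6 | 1-[(2R,6S,7R)-2,6-dimethyl-7-(prop-2-en-1-yl)oxepan-2-yl]propan-2-one | C=CC[C@H]1O[C@@](C)(CC(C)=O)CCC[C@@H]1C
F4 | step 6 | ({3-[(2R,6S,7R)-2,6-dimethyl-7-(prop-2-en-1-yl)oxepan-2-yl]prop-1-en-2-yl}oxy)trimethylsilane | C=CC[C@H]1O[C@@](C)(CC(=C)O[Si](C)(C)C)CCC[C@@H]1C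
F5 | step 6 | [(1R,6R,7S)-1,7-dimethyl-11-oxabicyclo[4.4.1]undec-3-en-3-yl]oxy(trimethyl)silane | C[Si](C)(C)OC2=CC[C@H]1O[C@](C)(CCC[C@@H]1C)C2
F6 | step 8 | (1R,6S,7S)-1,7-dimethyl-11-oxabicyclo[4.4.1]undec-4-en-3-one | O=C2C=C[C@H]1O[C@](C)(CCC[C@@H]1C)C2
F7 | step 8 | exo-2-hydroxy derivative of F6 | O=C2C=C[C@H]1O[C@](C)(CCC[C@@H]1C)[C@H]2O
F8 | step 8 | tert-butyldimethylsilyl ether of F7 | O=C2C=C[C@H]1O[C@](C)(CCC[C@@H]1C)[C@H]2O[Si](C)(C)C(C)(C)C
F9 | step 8 | tert-butyldimethylsilyl ether of 17 | O=C2[C@@H](CC(=O)OC)C[C@H]1O[C@](C)(CCC[C@@H]1C)[C@H]2O[Si](C)(C)C(C)(C)C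
F10 | step 9 | methyl [(1R,2S,3S,4R,6R,7S)-2,3-dihydroxy-1,7-dimethyl-11-oxabicyclo[4.4.1]undecan-4-yl]acetate | O[C@H]2[C@@H](CC(=O)OC)C[C@H]1O[C@](C)(CCC[C@@H]1C)[C@H]2O
F11 | step 9 | [(1R,2S,3S,4R,6R,7S)-2,3-dihydroxy-1,7-dimethyl-11-oxabicyclo[4.4.1]undecan-4-yl]acetic acid | O[C@H]2[C@@H](CC(=O)O)C[C@H]1O[C@](C)(CCC[C@@H]1C)[C@H]2O
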